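Assumption: the target has no stereocentres and no stereogenic double bonds, so no stereocontrol is needed; the side chain is read as unbranched C29 (nonacosyl).

**Retrosynthetic overview**
1. The target is opened at O1–C2: the pyranone ring (the only ring made; the benzene ring is bought) closes last, by a demethylative 6-endo-dig cyclisation of aryl ynone 6 that also frees both phenols.
2. Ynone 6 comes from a three-component Pd-catalysed carbonylative Sonogashira coupling of 2-iodo-1,3,5-trimethoxybenzene, CO (becomes C4) and hentriacont-1-yne (becomes C3, C2 and the chain).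
3. The alkyne comes from triacontanal by one-carbon Ohira–Bestmann homologation, and the aldehyde from commercial triacontan-1-ol.
4. The symmetric trimethoxyarene removes any regiochemical question in the ring closure; the classical Baker–Venkataraman/Claisen acylation of phloroacetophenone is deliberately not used.

**Route**

Step 1
Reactants: 1 triacontan-1-ol
Product: 2 triacontanal
Conditions: TEMPO (10 mol%), PhI(OAc)2 (1.2 equiv), CH2Cl2 (0.05 M), 38 °C, 6 h
Reagents that add atoms: none
Why: TEMPO/oxoammonium-catalysed alcohol oxidation stops at the aldehyde in anhydrous CH2Cl2 and tolerates the gentle warming needed to dissolve the C30 wax alcohol.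

Step 2
Reactants: 2 triacontanal
Product: 4 hentriacont-1-yne, via 1-diazohentriacont-1-ene 3 (not isolated)
Conditions: Ohira–Bestmann reagent (1.5 equiv), K2CO3 (2.5 equiv), THF/MeOH 2:1, 40 °C, 16 h
Reagents that add atoms: dimethyl (1-diazo-2-oxopropyl)phosphonate (Ohira–Bestmann reagent), CC(=O)C(=[N+]=[N-])P(=O)(OC)OC
Why: Seyferth–Gilbert homologation in its Ohira–Bestmann form: methanolysis gives the diazomethylphosphonate anion, Horner–Wadsworth–Emmons-type olefination gives diazoalkene 3, and loss of N2 with 1,2-H shift gives the terminal alkyne under a base mild enough to spare the enolisable aldehyde.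

Step 3
Reactants: 4 hentriacont-1-yne; 5 2-iodo-1,3,5-trimethoxybenzene (1.3 equiv)
Product: 6 1-(2,4,6-trimethoxyphenyl)dotriacont-2-yn-1-one
Conditions: PdCl2(PPh3)2 (5 mol%), Et3N (3 equiv), CO (5 bar), THF/toluene 1:1, 45 °C, 24 h, no CuI
Reagents that add atoms: carbon monoxide, [C-]#[O+]
Why: Copper-free carbonylative Sonogashira coupling: oxidative addition of the aryl iodide, CO insertion (favoured for electron-rich, ortho-substituted aryl-Pd and by CO pressure) and amine-assisted alkynylation of the aroyl-Pd give the ynone, with direct Sonogashira coupling suppressed by leaving out copper.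

Step 4
Reactants: 6 1-(2,4,6-trimethoxyphenyl)dotriacont-2-yn-1-one
Product: 9 5,7-dihydroxy-2-nonacosyl-4H-chromen-4-one, via ortho-phenol ynone 7 (not isolated), via 5-hydroxy-7-methoxychromone 8 (not isolated)
Conditions: BBr3 (6 equiv, 1 M in CH2Cl2), CH2Cl2, −78 °C → rt → 40 °C, 16 h; then MeOH/H2O, 50 °C, 1 h
Reagents that add atoms: none
Why: Proposed new method: BBr3 first cleaves one ortho-OMe by carbonyl chelation (7, held as its ArO–BBr2 chelate), which places the Lewis-acid-activated alkynone next to the second ortho-OMe; that oxygen attacks the β-alkyne carbon 6-endo-dig to an O-methyl oxonium that bromide demethylates (8), excess BBr3 then cleaves the 7-OMe, and any uncyclised o-hydroxy ynone or β-bromoenone closes to the same chromone in the acidic methanolic quench; the closest known reactions are the ICl-triggered demethylative 6-endo cyclisation of o-methoxyaryl ynones to chromones and routine BBr3 cleavage of 5,7-dimethoxychromone ethers.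

**Compound list**
1 | triacontan-1-ol | CCCCCCCCCCCCCCCCCCCCCCCCCCCCCCO | starting material
2 | triacontanal | CCCCCCCCCCCCCCCCCCCCCCCCCCCCCC=O | intermediate
3 | 1-diazohentriacont-1-ene | CCCCCCCCCCCCCCCCCCCCCCCCCCCCCC=C=[N+]=[N-] | intermediate (not isolated)
4 | hentriacont-1-yne | CCCCCCCCCCCCCCCCCCCCCCCCCCCCCC#C | intermediate
5 | 2-iodo-1,3,5-trimethoxybenzene | COc1cc(OC)c(I)c(OC)c1 | starting material
6 | 1-(2,4,6-trimethoxyphenyl)dotriacont-2-yn-1-one | CCCCCCCCCCCCCCCCCCCCCCCCCCCCCC#CC(=O)c1c(OC)cc(OC)cc1OC | intermediate
7 | 1-(2-hydroxy-4,6-dimethoxyphenyl)dotriacont-2-yn-1-one (present as its O–BBr2 chelate) | CCCCCCCCCCCCCCCCCCCCCCCCCCCCCC#CC(=O)c1c(O)cc(OC)cc1OC | intermediate (not isolated)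
8 | 5-hydroxy-7-methoxy-2-nonacosyl-4H-chromen-4-one (present as its boron chelate) | CCCCCCCCCCCCCCCCCCCCCCCCCCCCCc1cc(=O)c2c(O)cc(OC)cc2o1 | intermediate (not isolated)
9 | 5,7-dihydroxy-2-nonacosyl-4H-chromen-4-one | CCCCCCCCCCCCCCCCCCCCCCCCCCCCCc1cc(=O)c2c(O)cc(O)cc2o1 | target

**Totals**
Total step count: 4. Longest linear sequence: 4 steps (1 → 2 → 4 → 6 → 9).

**Three steps most likely to fail, with fallbacks**

First, step 3, the carbonylative coupling. The aryl iodide is di-ortho-substituted and the waxy alkyne is poorly soluble. Direct Sonogashira coupling or phosphine-induced isomerisation of the alkyl ynone to a dienone could compete. The fallback sets out from 4 and comes back at 6 without palladium or CO. Alkyne 4 is deprotonated with n-BuLi (THF, −20 → 0 °C) and added to commercial 2,4,6-trimethoxybenzaldehyde to give racemic 1-(2,4,6-trimethoxyphenyl)dotriacont-2-yn-1-ol F1. This acid-sensitive carbinol is worked up under basic conditions and oxidised with activated MnO2 (CH2Cl2, rt) to ynone 6.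

Second, step 4, the one-flask BBr3 cascade. Bromide adducts could persist, or demethylation at the 7-position could stop short. The fallback sets out from 6 and comes back at 9 through an enaminone instead of direct Lewis-acid activation of the ynone. Conjugate addition of Et2NH (5 equiv, THF/EtOH, 50 °C) to 6 gives (E)-3-(diethylamino)-1-(2,4,6-trimethoxyphenyl)dotriacont-2-en-1-one F2. Fusion of this with pyridinium chloride (190 °C, 2 h) removes all three methyl groups, and the freed ortho-phenol closes onto the β-carbon by addition–elimination with loss of diethylamine. This is the classical enaminone-to-chromone cyclisation and gives 9 directly.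

Third, step 2, the homologation. The C30 aldehyde is barely soluble in methanol-containing media and can form acetal or aldol by-products before it is olefinated. The fallback sets out from 2 and comes back at 4 by a Corey–Fuchs sequence in aprotic solvents. Aldehyde 2 with CBr4/PPh3 (CH2Cl2, 0 °C → rt) gives 1,1-dibromohentriacont-1-ene F3. Treatment with n-BuLi (2.2 equiv, THF, −78 °C → rt; Li/Br exchange, α-elimination and 1,2-shift), then water, gives alkyne 4.

**Further compounds**
F1 | step 3 | rac-1-(2,4,6-trimethoxyphenyl)dotriacont-2-yn-1-ol | CCCCCCCCCCCCCCCCCCCCCCCCCCCCCC#CC(O)c1c(OC)cc(OC)cc1OC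
F2 | step 4 | (E)-3-(diethylamino)-1-(2,4,6-trimethoxyphenyl)dotriacont-2-en-1-one | CCCCCCCCCCCCCCCCCCCCCCCCCCCCC/C(N(CC)CC)=C\C(=O)c1c(OC)cc(OC)cc1OC
F3 | step 2 | 1,1-dibromohentriacont-1-ene | CCCCCCCCCCCCCCCCCCCCCCCCCCCCCC=C(Br)Br
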